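Numbering used throughout: ring B is the dihydrofuran (O1, C2, C3, C3a, C7a); ring A is the fused benzene ring (C3a, C4 to C7, C7a); ring C is the aryl group on C2 (C1' to C6'); C9 is the hydroxymethyl carbon on C3.

## Analysis of the target

The target 19 is a 2-aryl-2,3-dihydrobenzofuran of the 8–5' neolignan family. Ring A carries a methoxy group on C7 and a 3-hydroxypropyl chain on C5, para to O1; ring C is a 4-hydroxy-3,5-dimethoxyphenyl group. The two stereocentres, C2 (S) and C3 (R), are adjacent, and ring C and the C9 arm lie trans across ring B. The C2–O1 bond is a benzylic aryl ether para to a free phenol, so it ionises easily to a quinone-methide-type cation. C2 can therefore be equilibrated, with trans the more stable arrangement, whereas C3 has no such pathway and must be made once in the correct absolute sense. Further sensitive points are the oxidisable phenol, three electron-rich arenes that rule out late electrophilic oxidants, and the 1,3-relationship of the C2 and C9 oxygens, which allows loss of C9 if a C2 cation lives too long. The real difficulty is the enantioselective construction of C3, a benzylic methine with no carbonyl or heteroatom through which an auxiliary or reduction catalyst could reach it. The plan rests on the C2–C3 bond: each of these neighbouring carbons holds exactly one aryl ring (C1' on C2, C3a on C3), with a heteroatom on C2 and C9 on C3. That pattern results when two different aryl groups are added anti across the double bond of an (E)-3-oxygenated prop-1-enylboron compound and boron is then exchanged for oxygen.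

## Retrosynthetic reasoning

**O1–C2 (19 from 17 through 18).** Ring B is opened at O1–C2 because this is the one bond of the ring that forms under thermodynamic control. The fully deprotected pentaol 18 has a C2 benzylic alcohol para to a phenol and the C7a phenol five atoms away. In acid, C2 becomes planar and is recaptured by the C7a oxygen anti to the C9 arm. The protected alcohol 17, with methoxymethyl acetals on both phenols and silyl ethers on both primary alcohols, releases 18 under the same acid. A displacement with inversion at C2 is not used: 17 carries its C2 oxygen on the face that O1 occupies in 19, so inversion would give the cis ring. The gain is an acyclic precursor in which only C3 needs absolute control.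

**C2–O to C2–B (17 from 16).** The C2 hydroxyl is traced to a carbon–boron bond in the boronic ester 16. Alkaline peroxide oxidation proceeds with retention, so the relative configuration made at the boron stage is carried into 17, and the oxidation also returns the diol 4.

**C2–C1' and C3–C3a (16 from 15, that is from 6, 14 and 11).** Both aryl–carbon bonds of the C2–C3 unit are cut at once. Forward, the syringyllithium 14 adds to boron of the (E)-alkenylboronic ester 6 to give the ate complex 15. A palladium catalyst bearing a chiral ferrocene bisphosphine then joins 15 with the ring A bromide 11: ring C shifts from boron to C2 while ring A bonds to C3. Cutting here is preferred because the three fragments are simple, each arene arrives with all its oxygen substituents, and the E geometry plus anti addition fixes the relative configuration while the ligand fixes the absolute one. Two adjustments make the step defensible for a β-substituted alkene and a bromide electrophile: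
- Boron carries the rigid cis-diol 4, whose shielded diolate oxygens disfavour direct transfer of an organic group from boron to palladium.
- A triflate salt is added to take up the bromide released from 11 and from the preparation of 14, since halide blocks the coordination site the alkene needs.

**Alkenylboron 6 (from 2 and 4; 2 from 1; 4 from 3).** Hydroboration of the silyl ether 2 of propargyl alcohol 1 puts boron on the terminal carbon with E geometry. The first-formed catechol ester 5 is exchanged in the same flask for the ester of 4. Diol 4 comes from acenaphthoquinone 3 by twofold methyl addition.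

**Ring A bromide 11 (from 10, 9, 8 and eugenol 7).** Eugenol 7 already has the ring A pattern: oxygen at the future C7a, methoxy at C7, a three-carbon chain para to oxygen, and a free ortho position that becomes C3a. Hydroboration–oxidation gives the primary alcohol 8. Phenol-directed bromination gives 9. Selective acetal protection of the phenol gives 10, and silylation gives 11. No carbon–carbon bond has to be made on ring A.

**Aryllithium 14 (from 13 and 12).** The commercial bromophenol 12 is protected as the methoxymethyl acetal 13, and bromine–lithium exchange gives 14. The acetal is chosen because it survives the aryllithium, the palladium step and the peroxide, and falls in the final acid step.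

## Alternatives that were turned down

**Alternative 1:** Oxidative ring contraction of a flavanone.
- Disconnection: C3–C3a, made by a 1,2-shift of the ring A carbon from the carbonyl carbon of the (2S)-flavanone A2 to its neighbour.
- Forward key step: a trivalent iodine oxidant with strong acid in an orthoester solvent turns A2 into its enol ether, attacks C3 and triggers the aryl shift to the trans ester A1, methyl (2S,3S)-5-(3-acetoxypropyl)-2-(4-acetoxy-3,5-dimethoxyphenyl)-7-methoxy-2,3-dihydrobenzofuran-3-carboxylate. Ester reduction and acetate removal would finish.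
- For: ring B and the C2 configuration are in place before the key step, the trans relationship comes from a stereospecific rearrangement, and C9 arrives at a convenient oxidation level.
- Against, for this target: ring C of A2 is very electron-rich, so its own 1,2-shift to an isoflavone-type product competes with the ring A shift. The strong acid can open the pyranone by retro-oxa-Michael reaction and erode C2. The oxidant can attack the oxygenated arenes. A2 itself needs a separate asymmetric synthesis, which makes the sequence long and linear.
- Comparison: this alternative is stronger in that the ring is never reopened and no late cation is needed. The chosen route offers convergence, no electrophilic oxidant on the electron-rich rings, and direct catalyst control of C3.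

**Alternative 2:** Ring A by alkyne (2+2+2) cyclotrimerisation.
- Disconnection: C3a–C7a, C4–C5 and C6–C7.
- Forward key step: under ruthenium catalysis the chiral 1,6-diyne A4 (a silyl ynol ether tethered through O1, C2 and C3 to a terminal alkyne) takes up the alkyne A5 to give A3. A3 is the trans-dihydrobenzofuran with a trimethylsilyl group on C7.
- For: rings A and B form in one step from acyclic material, and both stereocentres are fixed beforehand and are not touched by the cyclisation.
- Against: the ynol ether in A4 is fragile, and A4 needs its own multistep stereoselective synthesis. The position of the chain (C5 and not C6) depends on the regioselectivity of alkyne insertion. The silicon on C7 of A3 must then be replaced by methoxy through ipso-halogenation and carbon–oxygen coupling on an arene that offers other reactive positions. The route builds a benzene ring that eugenol supplies ready-made.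
- Comparison: it is equal or stronger in stereochemical security of ring B, and much weaker in step economy and in the late C7 oxygenation. The chosen route starts with every ring substituent in place.

**Alternative 3:** Aldol, then closure of the aldol oxygen onto ring A.
- Disconnection: C7a–O1.
- Forward key step: copper-catalysed intramolecular etherification with a diamine-type ligand and carbonate base couples the secondary benzylic alcohol of the syn-aldol-derived bromoarene A7 with C7a. This gives A6, the trans-dihydrobenzofuran lacking the C5 chain, with retention at C2.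
- For: both stereocentres come from an auxiliary-controlled syn aldol, and the closure is stereospecific, so no cation and no equilibration are involved. On stereochemical certainty this is the strongest plan.
- Against: the bromide of A7 sits between two ortho substituents, a hard case for copper-mediated coupling with a hindered secondary alkoxide, and oxidation of that alkoxide can compete. The C5 chain must be added after closure by bromination of A6 and cross-coupling. That bromination has to discriminate C5 from the open positions of the very electron-rich ring C. With auxiliary attachment and removal the sequence is roughly twice as long.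
- Comparison: the chosen route gives up that certainty at C2, which it does not need because C2 is reset under control of C3. In return it gains a three-fragment union with the chain already on ring A and a longest linear sequence of seven steps.

Key step: step 9

Assumption: the (Rp,Rp) enantiomer of the ferrocene bisphosphine named in step 9 is taken to direct palladium to the alkene face that leads to (1S,2R)-16; should the sense of induction prove opposite, its mirror-image ligand is used and nothing else changes.

## Route

Step 1
Reactants: 1 prop-2-yn-1-ol (propargyl alcohol)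
Product: 2 tert-butyldimethyl(prop-2-yn-1-yloxy)silane
Conditions: TBSCl, imidazole, CH2Cl2, 0 °C to rt
Reagents that add atoms: tert-butyldimethylsilyl chloride (TBSCl), CC(C)(C)[Si](C)(C)Cl
Why: Silyl ether formation on a primary alcohol; the ether masks the C9 oxygen through hydroboration, aryllithium addition and palladium catalysis and is a poor leaving group.

Step 2
Reactants: 3 acenaphthylene-1,2-dione (acenaphthoquinone)
Product: 4 cis-1,2-dimethyl-1,2-dihydroacenaphthylene-1,2-diol (meso, 1R,2S)
Conditions: AlMe3 (4 equiv), toluene, 0 °C to rt; dilute aq. HCl; recrystallisation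
Reagents that add atoms: trimethylaluminium, C[Al](C)C
Why: Twofold 1,2-addition of methyl to the 1,2-dione; the second methyl should enter anti to the bulky aluminium alkoxide from the first addition, giving the cis (meso) diol, the only isomer that can bridge boron in step 3.

Step 3
Reactants: 2 tert-butyldimethyl(prop-2-yn-1-yloxy)silane; 4 cis-1,2-dimethyl-1,2-dihydroacenaphthylene-1,2-diol
Product: 6 cyclic boronic ester of (E)-3-(tert-butyldimethylsilyloxy)prop-1-enylboronic acid with diol 4, via catechol boronate 5 (not isolated)
Conditions: catecholborane (1.1 equiv), Cy2BH (10 mol%), THF, rt; then 4, rt; aq. NaHCO3 wash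
Reagents that add atoms: catecholborane (1,3,2-benzodioxaborole), B1Oc2ccccc2O1
Why: Syn hydroboration of the terminal alkyne puts boron on the terminal carbon and gives the E alkene; transesterification of the labile aryl ester 5 with the aliphatic cis-diol 4 is downhill and yields a chromatography-stable ester.

Step 4
Reactants: 7 eugenol (4-allyl-2-methoxyphenol)
Product: 8 4-(3-hydroxypropyl)-2-methoxyphenol
Conditions: 9-BBN (2.5 equiv), THF, 0 °C to rt; then aq. NaOH, H2O2, 0 °C to rt
Reagents that add atoms: hydrogen peroxide, OO
Why: Anti-Markovnikov hydroboration–oxidation of the terminal alkene; the bulky borane should give only the primary alcohol, and the excess covers borane consumed by the phenol.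

Step 5
Reactants: 8 4-(3-hydroxypropyl)-2-methoxyphenol
Product: 9 2-bromo-4-(3-hydroxypropyl)-6-methoxyphenol
Conditions: NBS (1.0 equiv), i-Pr2NH (10 mol%), CH2Cl2, 0 °C
Reagents that add atoms: N-bromosuccinimide, O=C1CCC(=O)N1Br
Why: Electrophilic aromatic bromination directed by the free phenol: the para position is blocked by the chain and one ortho position by methoxy, so bromine should enter the remaining ortho carbon, the future C3a.

Step 6
Reactants: 9 2-bromo-4-(3-hydroxypropyl)-6-methoxyphenol
Product: 10 3-[3-bromo-5-methoxy-4-(methoxymethoxy)phenyl]propan-1-ol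
Conditions: MOMCl (1.1 equiv), K2CO3, acetone, 0 °C to rt
Reagents that add atoms: chloromethyl methyl ether (MOMCl), COCCl
Why: O-alkylation of a phenoxide (Williamson type); carbonate deprotonates the phenol but not the aliphatic alcohol, so the acetal should form on the phenolic oxygen only.

Step 7
Reactants: 10 3-[3-bromo-5-methoxy-4-(methoxymethoxy)phenyl]propan-1-ol
Product: 11 {3-[3-bromo-5-methoxy-4-(methoxymethoxy)phenyl]propoxy}(tert-butyl)dimethylsilane
Conditions: TBSCl, imidazole, DMF, rt
Reagents that add atoms: tert-butyldimethylsilyl chloride (TBSCl), CC(C)(C)[Si](C)(C)Cl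
Why: Silyl ether formation on the primary alcohol; it removes the last acidic proton, which would otherwise quench the ate complex in step 9.

Step 8
Reactants: 12 4-bromo-2,6-dimethoxyphenol
Product: 13 5-bromo-1,3-dimethoxy-2-(methoxymethoxy)benzene
Conditions: MOMCl, i-Pr2NEt, CH2Cl2, 0 °C to rt
Reagents that add atoms: chloromethyl methyl ether (MOMCl), COCCl
Why: O-alkylation of the phenol to the methoxymethyl acetal, which tolerates the aryllithium, the palladium step and alkaline peroxide and is removed by acid in step 11.

Step 9 (key step)
Reactants: 13 5-bromo-1,3-dimethoxy-2-(methoxymethoxy)benzene; 6 alkenylboronic ester of diol 4; 11 ring A bromide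
Product: 16 cyclic ester with diol 4 of (1S,2R)-3-(tert-butyldimethylsilyloxy)-2-[5-(3-(tert-butyldimethylsilyloxy)propyl)-3-methoxy-2-(methoxymethoxy)phenyl]-1-[3,5-dimethoxy-4-(methoxymethoxy)phenyl]propylboronic acid, via aryllithium 14 (not isolated), via boron ate complex 15 (not isolated)
Conditions: 13, t-BuLi (2.0 equiv), Et2O, −78 °C; 6, −78 °C to rt; solvent exchange to THF; Pd(OAc)2 (3 mol%), (Rp,Rp)-1,1'-bis[bis(4-methoxy-3,5-dimethylphenyl)phosphino]-2,2'-bis[(S)-α-(dimethylamino)benzyl]ferrocene (3.6 mol%), 11 (limiting), KOTf (3 equiv), THF, 60 °C
Reagents that add atoms: none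
Why: Bromine–lithium exchange gives 14, which adds to boron of 6 to form 15; zerovalent palladium, formed from Pd(OAc)2 and the bisphosphine, inserts into the C–Br bond of 11, and the arylpalladium, freed of bromide as KBr, binds the alkene of 15. Ring C then shifts from boron to C2 anti to palladium while palladium bonds C3 (1,2-metallate shift), and reductive elimination with retention forms C3–C3a. The closest known reaction is the palladium-catalysed conjunctive cross-coupling of alkenylboron ate complexes with aryl electrophiles, known also for β-substituted alkenylboron esters of diol 4 and for halide electrophiles in the presence of a triflate salt. No ring is closed. The anti addition across the E alkene fixes the relative configuration of C2 and C3, and the chiral bisphosphine on palladium selects the alkene face and so the absolute configuration of both centres. The step needs the metallate shift to beat direct Suzuki–Miyaura transfer of an aryl or alkenyl group from boron; the methyl groups and acenaphthene wall of the diolate shield the boron-bound oxygens from palladium, which should secure this. It also needs reductive elimination to outrun β-silyloxy elimination towards C9, which the chelating bisphosphine and the poor leaving ability of a silyl ether should favour.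

Step 10
Reactants: 16 boronic ester
Product: 17 (1S,2R)-3-(tert-butyldimethylsilyloxy)-2-[5-(3-(tert-butyldimethylsilyloxy)propyl)-3-methoxy-2-(methoxymethoxy)phenyl]-1-[3,5-dimethoxy-4-(methoxymethoxy)phenyl]propan-1-ol
Conditions: aq. NaOH (3 M), H2O2 (30%), THF, 0 °C to rt
Reagents that add atoms: hydrogen peroxide, OO
Why: Oxidation of the carbon–boron bond: hydroperoxide adds to boron and C2 migrates from boron to oxygen with retention, so the C2 alcohol keeps the configuration set in step 9; silyl ethers and acetals are stable to cold alkaline peroxide.

Step 11
Reactants: 17 protected alcohol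
Product: 19 4-[(2S,3R)-3-(hydroxymethyl)-5-(3-hydroxypropyl)-7-methoxy-2,3-dihydro-1-benzofuran-2-yl]-2,6-dimethoxyphenol, via deprotected pentaol 18 (not isolated)
Conditions: HCl (1.25 M in MeOH)–THF 1:1, 0.02 M, 40 °C
Reagents that add atoms: none
Why: Acid solvolysis removes both silyl ethers and both acetals; the C2 benzylic alcohol, para to the freed ring C phenol, ionises to a quinone-methide-type cation that the C7a phenol captures in a 5-exo-trig cyclodehydration. C2 is planar at that stage, so its final configuration is set here by C3: closure anti to the C9 arm gives the trans ring, also the more stable isomer under reversible ionisation, while C3 is untouched.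

## Compound list

1 | prop-2-yn-1-ol | C#CCO | starting material
2 | tert-butyldimethyl(prop-2-yn-1-yloxy)silane | C#CCO[Si](C)(C)C(C)(C)C | intermediate
3 | acenaphthylene-1,2-dione | O=C1C(=O)c2cccc3cccc1c23 | starting material
4 | cis-1,2-dimethyl-1,2-dihydroacenaphthylene-1,2-diol (meso) | C[C@]1(O)[C@@](C)(O)c2cccc3cccc1c23 | intermediate
5 | 2-[(E)-3-(tert-butyldimethylsilyloxy)prop-1-enyl]-1,3,2-benzodioxaborole | CC(C)(C)[Si](C)(C)OC/C=C/B1Oc2ccccc2O1 | intermediate (not isolated)
6 | cyclic ester of (E)-3-(tert-butyldimethylsilyloxy)prop-1-enylboronic acid with diol 4 | CC(C)(C)[Si](C)(C)OC/C=C/B1O[C@]2(C)c3cccc4cccc(c34)[C@]2(C)O1 | intermediate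
7 | eugenol (4-allyl-2-methoxyphenol) | COc1cc(CC=C)ccc1O | starting material
8 | 4-(3-hydroxypropyl)-2-methoxyphenol | COc1cc(CCCO)ccc1O | intermediate
9 | 2-bromo-4-(3-hydroxypropyl)-6-methoxyphenol | COc1cc(CCCO)cc(Br)c1O | intermediate
10 | 3-[3-bromo-5-methoxy-4-(methoxymethoxy)phenyl]propan-1-ol | COCOc1c(Br)cc(CCCO)cc1OC | intermediate
11 | {3-[3-bromo-5-methoxy-4-(methoxymethoxy)phenyl]propoxy}(tert-butyl)dimethylsilane | COCOc1c(Br)cc(CCCO[Si](C)(C)C(C)(C)C)cc1OC | intermediate
12 | 4-bromo-2,6-dimethoxyphenol | COc1cc(Br)cc(OC)c1O | starting material
13 | 5-bromo-1,3-dimethoxy-2-(methoxymethoxy)benzene | COCOc1c(OC)cc(Br)cc1OC | intermediate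
14 | 3,5-dimethoxy-4-(methoxymethoxy)phenyllithium | [Li]c1cc(OC)c(OCOC)c(OC)c1 | intermediate (not isolated)
15 | lithium borate (ate complex) from 6 and 14; orientation at boron not defined | [Li+].CC(C)(C)[Si](C)(C)OC/C=C/[B-]1(c5cc(OC)c(OCOC)c(OC)c5)O[C@]2(C)c3cccc4cccc(c34)[C@]2(C)O1 | intermediate (not isolated)
16 | cyclic ester with diol 4 of (1S,2R)-3-(tert-butyldimethylsilyloxy)-2-[5-(3-(tert-butyldimethylsilyloxy)propyl)-3-methoxy-2-(methoxymethoxy)phenyl]-1-[3,5-dimethoxy-4-(methoxymethoxy)phenyl]propylboronic acid | COCOc1c(OC)cc(cc1OC)[C@@H](B1O[C@]2(C)c3cccc4cccc(c34)[C@]2(C)O1)[C@H](c1cc(CCCO[Si](C)(C)C(C)(C)C)cc(OC)c1OCOC)CO[Si](C)(C)C(C)(C)C | intermediate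
17 | (1S,2R)-3-(tert-butyldimethylsilyloxy)-2-[5-(3-(tert-butyldimethylsilyloxy)propyl)-3-methoxy-2-(methoxymethoxy)phenyl]-1-[3,5-dimethoxy-4-(methoxymethoxy)phenyl]propan-1-ol | COCOc1c(OC)cc(cc1OC)[C@@H](O)[C@H](c1cc(CCCO[Si](C)(C)C(C)(C)C)cc(OC)c1OCOC)CO[Si](C)(C)C(C)(C)C | intermediate
18 | 4-[(1S,2R)-1,3-dihydroxy-2-[2-hydroxy-5-(3-hydroxypropyl)-3-methoxyphenyl]propyl]-2,6-dimethoxyphenol | COc1cc(cc(OC)c1O)[C@@H](O)[C@H](c1cc(CCCO)cc(OC)c1O)CO | intermediate (not isolated)
19 | 4-[(2S,3R)-3-(hydroxymethyl)-5-(3-hydroxypropyl)-7-methoxy-2,3-dihydro-1-benzofuran-2-yl]-2,6-dimethoxyphenol | COc1cc([C@H]2Oc3c(OC)cc(CCCO)cc3[C@@H]2CO)cc(OC)c1O | target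

## Step count and least certain steps

Total: 11 steps. Longest linear sequence: 7 steps (steps 4, 5, 6, 7, 9, 10, 11, from eugenol).

**Step 9 (key step).**
- Most likely failures: direct Suzuki–Miyaura transfer from the ate complex instead of the metallate shift; slow oxidative addition into the electron-rich bromide with its ortho acetal; β-silyloxy elimination from the alkylpalladium intermediate; inhibition by residual bromide; insufficient facial discrimination by the ligand on a β-substituted, allylically oxygenated alkene. Any loss in enantiomeric purity at C3 is carried to the target.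
- Fallback: an auxiliary-controlled aldol, setting out from 11 and from the aryllithium 14 and rejoining at 19 through the pentaol 18.
  - Coupling of 11 with the Reformatsky reagent BrZnCH2CO2Et (Pd(dba)2, XPhos, THF) should give ethyl 2-[5-(3-(tert-butyldimethylsilyloxy)propyl)-3-methoxy-2-(methoxymethoxy)phenyl]acetate F1.
  - LiOH should give the corresponding arylacetic acid F2.
  - Pivaloyl mixed anhydride and lithiated (S)-4-benzyloxazolidin-2-one should give the N-arylacetyl oxazolidinone F3.
  - Quenching 14 with DMF gives 3,5-dimethoxy-4-(methoxymethoxy)benzaldehyde F4.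
  - The Bu2BOTf/i-Pr2NEt syn aldol of F3 with F4 should give the (2S,3S) aldol adduct F5, with C3 of the target set by the auxiliary.
  - LiBH4 should release the (1S,2R)-1,3-diol F6, which differs from 17 only in its free C9 hydroxyl and is taken to 19 under the conditions of step 11.

**Step 11.**
- Most likely failures: intermolecular capture of the C2 cation by another electron-rich ring; electrophilic attack on the phenols by the one-carbon fragment released from the acetals; fragmentation of the cation with loss of C9; incomplete trans selectivity if closure is not reversible.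
- Fallback: close the ring before deprotection, setting out from 17 and returning at 19. BF3·OEt2 in CH2Cl2 at −78 to −40 °C ionises only the C2 alcohol. The ring A acetal oxygen should capture the cation with loss of its methoxymethyl group, giving the protected trans-dihydrobenzofuran F7. Mild HCl in MeOH then removes the remaining acetal and the silyl ethers from a ring that is already closed.

**Step 3.**
- Most likely failures: incomplete ester exchange with the hindered tertiary diol; protodeboronation of the catechol ester during handling.
- Fallback: go through isolable boron intermediates, setting out from 2 and returning at 6. Hydroboration of 2 with pinacolborane catalysed by Cp2Zr(H)Cl gives the (E)-pinacol boronic ester F8. NaIO4/NH4OAc in aqueous acetone cleaves it to (E)-3-(tert-butyldimethylsilyloxy)prop-1-enylboronic acid F9. Condensation of F9 with 4 over MgSO4 gives 6.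

**Step 5.**
- Most likely failures: bromination para to the methoxy group instead of ortho to the phenol; twofold bromination.
- Fallback: replace electrophilic substitution by directed ortho-metalation, setting out from 8 and returning at 11. Phenol-selective acetal formation (MOMCl, K2CO3) gives 3-[3-methoxy-4-(methoxymethoxy)phenyl]propan-1-ol F10. Silylation gives tert-butyl{3-[3-methoxy-4-(methoxymethoxy)phenyl]propoxy}dimethylsilane F11. n-BuLi/TMEDA lithiates the only position ortho to the acetal oxygen, and quenching with BrCCl2CCl2Br gives 11 directly.

## Further compounds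

F1 | step 9 | ethyl 2-[5-(3-(tert-butyldimethylsilyloxy)propyl)-3-methoxy-2-(methoxymethoxy)phenyl]acetate | CCOC(=O)Cc1cc(CCCO[Si](C)(C)C(C)(C)C)cc(OC)c1OCOC
F2 | step 9 | 2-[5-(3-(tert-butyldimethylsilyloxy)propyl)-3-methoxy-2-(methoxymethoxy)phenyl]acetic acid | OC(=O)Cc1cc(CCCO[Si](C)(C)C(C)(C)C)cc(OC)c1OCOC
F3 | step 9 | (S)-4-benzyl-3-{2-[5-(3-(tert-butyldimethylsilyloxy)propyl)-3-methoxy-2-(methoxymethoxy)phenyl]acetyl}oxazolidin-2-one | O=C1OC[C@H](Cc2ccccc2)N1C(=O)Cc1cc(CCCO[Si](C)(C)C(C)(C)C)cc(OC)c1OCOC
F4 | step 9 | 3,5-dimethoxy-4-(methoxymethoxy)benzaldehyde | COCOc1c(OC)cc(C=O)cc1OC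
F5 | step 9 | (S)-4-benzyl-3-{(2S,3S)-2-[5-(3-(tert-butyldimethylsilyloxy)propyl)-3-methoxy-2-(methoxymethoxy)phenyl]-3-[3,5-dimethoxy-4-(methoxymethoxy)phenyl]-3-hydroxypropanoyl}oxazolidin-2-one | O=C1OC[C@H](Cc2ccccc2)N1C(=O)[C@@H](c1cc(CCCO[Si](C)(C)C(C)(C)C)cc(OC)c1OCOC)[C@H](O)c1cc(OC)c(OCOC)c(OC)c1
F6 | step 9 | (1S,2R)-2-[5-(3-(tert-butyldimethylsilyloxy)propyl)-3-methoxy-2-(methoxymethoxy)phenyl]-1-[3,5-dimethoxy-4-(methoxymethoxy)phenyl]propane-1,3-diol | OC[C@@H](c1cc(CCCO[Si](C)(C)C(C)(C)C)cc(OC)c1OCOC)[C@H](O)c1cc(OC)c(OCOC)c(OC)c1
F7 | step 11 | tert-butyl{3-[(2S,3R)-3-(tert-butyldimethylsilyloxymethyl)-2-[3,5-dimethoxy-4-(methoxymethoxy)phenyl]-7-methoxy-2,3-dihydro-1-benzofuran-5-yl]propoxy}dimethylsilane | COCOc1c(OC)cc(cc1OC)[C@H]1Oc2c(OC)cc(CCCO[Si](C)(C)C(C)(C)C)cc2[C@@H]1CO[Si](C)(C)C(C)(C)C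
F8 | step 3 | (E)-3-(tert-butyldimethylsilyloxy)prop-1-enylboronic acid pinacol ester | CC1(C)OB(/C=C/CO[Si](C)(C)C(C)(C)C)OC1(C)C
F9 | step 3 | (E)-3-(tert-butyldimethylsilyloxy)prop-1-enylboronic acid | OB(O)/C=C/CO[Si](C)(C)C(C)(C)C
F10 | step 5 | 3-[3-methoxy-4-(methoxymethoxy)phenyl]propan-1-ol | COCOc1ccc(CCCO)cc1OC
F11 | step 5 | tert-butyl{3-[3-methoxy-4-(methoxymethoxy)phenyl]propoxy}dimethylsilane | COCOc1ccc(CCCO[Si](C)(C)C(C)(C)C)cc1OC
A1 | alternative 1 | methyl (2S,3S)-5-(3-acetoxypropyl)-2-(4-acetoxy-3,5-dimethoxyphenyl)-7-methoxy-2,3-dihydro-1-benzofuran-3-carboxylate | COc1cc([C@H]2Oc3c(OC)cc(CCCOC(C)=O)cc3[C@@H]2C(=O)OC)cc(OC)c1OC(C)=O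
A2 | alternative 1 | (2S)-6-(3-acetoxypropyl)-2-(4-acetoxy-3,5-dimethoxyphenyl)-8-methoxychroman-4-one | COc1cc([C@H]2Oc3c(OC)cc(CCCOC(C)=O)cc3C(=O)C2)cc(OC)c1OC(C)=O
A3 | alternative 2 | (2S,3R)-2-(4-benzyloxy-3,5-dimethoxyphenyl)-3-(tert-butyldimethylsilyloxymethyl)-5-(3-(tert-butyldimethylsilyloxy)propyl)-7-trimethylsilyl-2,3-dihydro-1-benzofuran | COc1cc([C@H]2Oc3c([Si](C)(C)C)cc(CCCO[Si](C)(C)C(C)(C)C)cc3[C@@H]2CO[Si](C)(C)C(C)(C)C)cc(OC)c1OCc1ccccc1
A4 | alternative 2 | tert-butyl{(2R,3S)-3-(4-benzyloxy-3,5-dimethoxyphenyl)-2-ethynyl-3-[(trimethylsilyl)ethynyloxy]propoxy}dimethylsilane | C[Si](C)(C)C#CO[C@H](c1cc(OC)c(OCc2ccccc2)c(OC)c1)[C@@H](CO[Si](C)(C)C(C)(C)C)C#C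
A5 | alternative 2 | tert-butyldimethyl(pent-4-yn-1-yloxy)silane | C#CCCCO[Si](C)(C)C(C)(C)C
A6 | alternative 3 | (2S,3R)-3-(tert-butyldimethylsilyloxymethyl)-2-[3,5-dimethoxy-4-(triisopropylsilyloxy)phenyl]-7-methoxy-2,3-dihydro-1-benzofuran | COc1cc([C@H]2Oc3c(OC)cccc3[C@@H]2CO[Si](C)(C)C(C)(C)C)cc(OC)c1O[Si](C(C)C)(C(C)C)C(C)C
A7 | alternative 3 | (1S,2R)-2-(2-bromo-3-methoxyphenyl)-3-(tert-butyldimethylsilyloxy)-1-[3,5-dimethoxy-4-(triisopropylsilyloxy)phenyl]propan-1-ol | COc1cc([C@@H](O)[C@@H](CO[Si](C)(C)C(C)(C)C)c2cccc(OC)c2Br)cc(OC)c1O[Si](C(C)C)(C(C)C)C(C)C
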